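**Plan**

Locants: chroman O1, C2 (O–CH), C3 (C–Me), C4 (CH–iBu); Ca and Cb are the CH2 groups on C3 and on the spiro carbon Cs; the cyclohexene is Cs–C2'H=C3'(iPr)–C4'H2–C5'H2–C6'H(Me).
Enabling feature: Cs is flanked by the alkene carbon C2', so the cyclohexene is a latent menthone (C2'=O, C3'H–iPr) with Cs as its α-carbon; in the cyclopentane Cs–C2–C3–Ca–Cb this puts Cb one SN2 step from the enolate and makes C2 a β-aryloxy ketone carbon that can epimerize by retro-oxa-Michael/oxa-Michael.
Cuts: Cb–Cs (enolate alkylation, cyclopentane closed last), C2–Cs (anomeric oxocarbenium + menthone silyl enol ether), C2'=C3' back to the activating ketone (enol triflate), both CHO and both OH back to a dimethoxyarene, the pyranone by Pechmann condensation.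
Forward: arene → coumarin → chroman-2-one (C4, then C3) → anomeric acetate → union with (−)-menthone at C2 → cyclopentane by spiro-alkylation → enol triflate → twofold formylation → alkene → demethylation.
Stereochemistry: C4 from an asymmetric CuH conjugate reduction, C3 from methylation anti to the isobutyl group, C6' from (−)-menthone, Cs from alkylation anti to the C6' methyl group, C2 from equilibration funnelled through the only epimer able to close the cis-fused ring.

Key step: step 9

Remark: the antipode of DTBM-SEGPHOS in step 2 is taken to be the one that gives (R)-4; a test reduction would fix which antipode this is.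

**Route**

Step 1
Reactants: 1 3,5-dimethoxyphenol; 2 ethyl 5-methyl-3-oxohexanoate
Product: 3 4-isobutyl-5,7-dimethoxy-2H-chromen-2-one
Conditions: conc. H2SO4, 0 °C to rt
Reagents that add atoms: none
Why: Pechmann condensation (transesterification, then intramolecular hydroxyalkylation and dehydration) on a symmetric, doubly activated phenol whose two ortho positions are equivalent, so a single coumarin with the isobutyl group at C4 is expected and no stereocenter arises.

Step 2
Reactants: 3 4-isobutyl-5,7-dimethoxy-2H-chromen-2-one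
Product: 4 (R)-4-isobutyl-5,7-dimethoxychroman-2-one
Conditions: Cu(OAc)2·H2O (cat.), DTBM-SEGPHOS (cat.), (EtO)2MeSiH, t-BuOH, toluene, rt
Reagents that add atoms: none
Why: Copper hydride catalysed asymmetric conjugate reduction of a β-aryl-β-alkyl unsaturated lactone (1,4-hydride delivery, then protonation of the copper enolate by t-BuOH) is well precedented for 4-substituted coumarins, and the chiral bisphosphine sets C4 as R.

Step 3
Reactants: 4 (R)-4-isobutyl-5,7-dimethoxychroman-2-one
Product: 5 (3R,4R)-3-[2-(tert-butyldimethylsilyloxy)ethyl]-4-isobutyl-5,7-dimethoxychroman-2-one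
Conditions: LiN(SiMe3)2, THF, −78 °C; silyloxyethyl iodide, DMPU, −78 to −30 °C
Reagents that add atoms: tert-butyl(2-iodoethoxy)dimethylsilane, CC(C)(C)[Si](C)(C)OCCI
Why: Alkylation of the lithium lactone enolate with a primary iodide at low temperature (to outrun ketene formation) installs the two-carbon arm Ca–Cb trans to the C4 isobutyl group, a provisional C3 configuration that is erased by re-enolization in step 4.

Step 4
Reactants: 5 (3R,4R)-3-[2-(tert-butyldimethylsilyloxy)ethyl]-4-isobutyl-5,7-dimethoxychroman-2-one
Product: 6 3-[2-(tert-butyldimethylsilyloxy)ethyl]-4-isobutyl-5,7-dimethoxy-3-methylchroman-2-one (C4 geometry as in 4; C3 methyl trans and silyloxyethyl arm cis to isobutyl)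
Conditions: LiN(iPr)2, THF, −78 °C; MeI, −78 to −40 °C
Reagents that add atoms: iodomethane, CI
Why: Second enolate alkylation: iodomethane approaches the planar C3 of the lactone enolate on the face anti to the pseudoaxial C4 isobutyl group, so the quaternary C3 is formed with methyl trans and the silyloxyethyl arm cis to isobutyl, as the target requires.

Step 5
Reactants: 6 3-[2-(tert-butyldimethylsilyloxy)ethyl]-4-isobutyl-5,7-dimethoxy-3-methylchroman-2-one
Product: 8 2-acetoxy-3-[2-(tert-butyldimethylsilyloxy)ethyl]-4-isobutyl-5,7-dimethoxy-3-methylchroman (C3 and C4 as in 6; both C2 epimers), via lactol 7 (not isolated)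
Conditions: i-Bu2AlH, CH2Cl2, −78 °C; sodium potassium tartrate work-up; then Ac2O, pyridine, DMAP (cat.), CH2Cl2, 0 °C
Reagents that add atoms: acetic anhydride, CC(=O)OC(C)=O
Why: Half-reduction of the lactone by i-Bu2AlH at −78 °C followed by acetylation of the hemiacetal gives the anomeric acetate, the usual precursor of a cyclic oxocarbenium ion, and the configuration at C2 is of no consequence.

Step 6
Reactants: 9 (−)-menthone, (2S,5R)-2-isopropyl-5-methylcyclohexan-1-one
Product: 10 (3R,6S)-6-isopropyl-3-methyl-1-(trimethylsilyloxy)cyclohex-1-ene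
Conditions: LiN(iPr)2, THF, −78 °C; Me3SiCl
Reagents that add atoms: chlorotrimethylsilane, C[Si](C)(C)Cl
Why: Kinetic deprotonation of menthone by the bulky amide takes place at the α-methylene (future Cs) and not at the isopropyl-bearing methine, and O-silylation traps this enolate as the less substituted silyl enol ether without touching either stereocenter.

Step 7
Reactants: 8 2-acetoxy-3-[2-(tert-butyldimethylsilyloxy)ethyl]-4-isobutyl-5,7-dimethoxy-3-methylchroman; 10 (3R,6S)-6-isopropyl-3-methyl-1-(trimethylsilyloxy)cyclohex-1-ene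
Product: 11 3-[2-(tert-butyldimethylsilyloxy)ethyl]-4-isobutyl-2-(3-isopropyl-6-methyl-2-oxocyclohexyl)-5,7-dimethoxy-3-methylchroman (C3 and C4 as in 6; ring methyl carbon as in menthone; mixture at C2 and at the ring carbon bonded to C2)
Conditions: Me3SiOTf (cat.), CH2Cl2, −78 to −40 °C
Reagents that add atoms: none
Why: Mukaiyama-type addition of the silyl enol ether to the aryl oxocarbenium ion released from the anomeric acetate by Me3SiOTf forms the C2–Cs bond; attack anti to the isobutyl group and the larger C3 arm should favour the 2,3-trans epimer, which is acceptable because C2 is re-equilibrated in step 9 and Cs is re-enolized.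

Step 8
Reactants: 11 silyl ether ketone from step 7
Product: 12 3-(2-bromoethyl)-4-isobutyl-2-(3-isopropyl-6-methyl-2-oxocyclohexyl)-5,7-dimethoxy-3-methylchroman (stereochemistry as in 11)
Conditions: Ph3PBr2, CH2Cl2, 0 °C to rt
Reagents that add atoms: dibromotriphenylphosphorane, BrP(Br)(c1ccccc1)(c1ccccc1)c1ccccc1
Why: Appel-type conversion of a primary silyl ether into the bromide by Ph3PBr2 (oxyphosphonium formation and SN2 displacement at Cb) leaves the ketone, the aryl ethers and all stereocenters untouched.

Step 9
Reactants: 12 bromo ketone from step 8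
Product: 14 spiro ketone: 4-isobutyl-5,7-dimethoxy-3-methylchroman cis-fused at C2–C3 to the cyclopentane Cs–C2–C3–Ca–Cb whose Cs is spiro to 3-isopropyl-6-methylcyclohexan-2-one (C2'=O; configuration at C2 C3 C4 Cs C6' as in the target; C3' epimers), via ring-opened enone 13 (not isolated)
Conditions: t-BuOK, t-BuOH/THF, high dilution, 0 °C to rt
Reagents that add atoms: none
Why: t-BuOK forms the ketone enolates reversibly, and the enolate at the α-carbon that carries the chroman (future Cs) either alkylates directly or, in the 2,3-trans epimer, expels the phenoxide (E1cB, retro-oxa-Michael) to the ring-opened enone 13, which re-closes the pyran by 6-exo-trig oxa-Michael addition on either face, so that C2 equilibrates under the reaction conditions. Only the epimer whose enolate carbon is cis to the bromoethyl arm can reach Cb, and its irreversible 5-exo-tet C-alkylation (enolate double bond exocyclic to the new ring) closes the cyclopentane; the closest known reaction types are the intramolecular ketone enolate alkylation used for spiroannulation and the Michael-initiated ring closure. C2 is thus set by the ring constraint (only a cis-fused cyclopenta[b]chroman can form), and Cs by the neighbouring C6' methyl stereocenter of menthone: A(1,2) strain with the chromanyl substituent holds that methyl pseudoaxial and Cb enters on the opposite enolate face, which leaves Cb trans and C2 cis to the methyl as in the target. The step needs C-alkylation at Cs in preference to O-alkylation and to reaction of the other enolate; the isopropyl-side enolate, the enolate oxygen and the liberated phenoxide could each reach Cb only through a seven-membered transition state, so the five-membered closure should dominate at high dilution. The product has no hydrogen at Cs, so neither retro-oxa-Michael cleavage nor epimerization can follow.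

Step 10
Reactants: 14 spiro ketone from step 9
Product: 15 enol triflate of 14 (C2'(OTf)=C3'(iPr); other stereocenters as in 14)
Conditions: KN(SiMe3)2, THF, −78 °C; PhNTf2, −78 °C to rt
Reagents that add atoms: N-phenylbis(trifluoromethanesulfonimide), O=S(=O)(N(c1ccccc1)S(=O)(=O)C(F)(F)F)C(F)(F)F
Why: Enol triflate formation: the spiro ketone has a single α-hydrogen, at C3', so KN(SiMe3)2 can give only the C2'=C3' enolate, which is O-sulfonylated by PhNTf2 with loss of the inconsequential C3' stereocenter.

Step 11
Reactants: 15 enol triflate from step 10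
Product: 17 6,8-diformyl enol triflate (5,7-dimethoxy; stereocenters as in 15), via bis(chloromethoxymethyl) arene 16 (not isolated)
Conditions: Cl2CHOMe, TiCl4, CH2Cl2, −78 to 0 °C; H2O work-up
Reagents that add atoms: dichloromethyl methyl ether, COC(Cl)Cl; water, O
Why: Twofold Rieche formylation (electrophilic substitution by the chloromethoxymethyl cation, then hydrolysis) at C6 and C8, the only free and doubly oxygen-flanked arene positions, carried out while the future alkene is still masked as an acid-stable enol triflate.

Step 12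
Reactants: 17 diformyl enol triflate from step 11
Product: 18 5,7-di-O-methyl ether of the target
Conditions: Pd(OAc)2 (cat.), PPh3, HCO2H, n-Bu3N, DMF, 60 °C
Reagents that add atoms: none
Why: Pd(OAc)2/PPh3-catalysed formate reduction of the enol triflate (oxidative addition, decarboxylation of the formate ligand, reductive elimination of C–H) unveils the C2'=C3' alkene exactly where the ketone was, and aryl aldehydes and ethers are inert.

Step 13
Reactants: 18 5,7-di-O-methyl ether of the target
Product: 19 target CNP0121396.1
Conditions: NaSEt, DMF, 100 °C; then aq. HCl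
Reagents that add atoms: none
Why: Thiolate demethylation (SN2 at the methyl groups) of the two aryl methyl ethers, each activated by an ortho formyl group, gives after acidification the target; the C2–O1 bond is flanked by two quaternary carbons and the alkene is inert to thiolate.

**Compound list**

1 | 3,5-dimethoxyphenol | COc1cc(O)cc(OC)c1 | starting material
2 | ethyl 5-methyl-3-oxohexanoate | CCOC(=O)CC(=O)CC(C)C | starting material
3 | 4-isobutyl-5,7-dimethoxy-2H-chromen-2-one | CC(C)CC1=CC(=O)Oc2cc(OC)cc(OC)c21 | intermediate
4 | (R)-4-isobutyl-5,7-dimethoxychroman-2-one | CC(C)C[C@H]1c2c(OC)cc(OC)cc2OC(=O)C1 | intermediate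
5 | (3R,4R)-3-[2-(tert-butyldimethylsilyloxy)ethyl]-4-isobutyl-5,7-dimethoxychroman-2-one (arm trans to isobutyl) | CC(C)C[C@H]1c2c(OC)cc(OC)cc2OC(=O)[C@@H]1CCO[Si](C)(C)C(C)(C)C | intermediate
6 | 3-[2-(tert-butyldimethylsilyloxy)ethyl]-4-isobutyl-5,7-dimethoxy-3-methylchroman-2-one, C4 geometry as in 4, C3 methyl trans and arm cis to isobutyl | CC(C)C[C@H]1c2c(OC)cc(OC)cc2OC(=O)[C@@]1(C)CCO[Si](C)(C)C(C)(C)C | intermediate
7 | chroman-2-ol (lactol) of 6, both C2 epimers | CC(C)C[C@H]1c2c(OC)cc(OC)cc2OC(O)[C@@]1(C)CCO[Si](C)(C)C(C)(C)C | intermediate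
8 | 2-acetoxy-3-[2-(tert-butyldimethylsilyloxy)ethyl]-4-isobutyl-5,7-dimethoxy-3-methylchroman, both C2 epimers | CC(C)C[C@H]1c2c(OC)cc(OC)cc2OC(OC(C)=O)[C@@]1(C)CCO[Si](C)(C)C(C)(C)C | intermediate
9 | (−)-menthone, (2S,5R)-2-isopropyl-5-methylcyclohexan-1-one | CC(C)[C@@H]1CC[C@@H](C)CC1=O | starting material
10 | (3R,6S)-6-isopropyl-3-methyl-1-(trimethylsilyloxy)cyclohex-1-ene | CC(C)[C@@H]1CC[C@@H](C)C=C1O[Si](C)(C)C | intermediate
11 | 3-[2-(tert-butyldimethylsilyloxy)ethyl]-4-isobutyl-2-(3-isopropyl-6-methyl-2-oxocyclohexyl)-5,7-dimethoxy-3-methylchroman, mixture at C2 and at the ring carbon bonded to C2 | CC(C)C[C@H]1c2c(OC)cc(OC)cc2OC([C@@]1(C)CCO[Si](C)(C)C(C)(C)C)C1C(=O)[C@H](C(C)C)CC[C@H]1C | intermediate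
12 | 3-(2-bromoethyl)-4-isobutyl-2-(3-isopropyl-6-methyl-2-oxocyclohexyl)-5,7-dimethoxy-3-methylchroman, stereochemistry as in 11 | CC(C)C[C@H]1c2c(OC)cc(OC)cc2OC([C@@]1(C)CCBr)C1C(=O)[C@H](C(C)C)CC[C@H]1C | intermediate
13 | ring-opened enone: 6-alkylidene menthone bearing the free 2-hydroxy-4,6-dimethoxyphenyl group and the bromoethyl arm | CC(C)C[C@@H](c1c(O)cc(OC)cc1OC)[C@](C)(CCBr)C=C1C(=O)C(C(C)C)CC[C@H]1C | intermediate
14 | spiro ketone (C2'=O), configuration at C2, C3, C4, Cs and C6' as in the target, C3' epimers | CC(C)C[C@H]1c2c(OC)cc(OC)cc2O[C@@H]2[C@@]1(C)CC[C@@]21C(=O)C(C(C)C)CC[C@H]1C | intermediate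
15 | enol triflate of 14, C2'(OTf)=C3'(iPr) | CC(C)C[C@H]1c2c(OC)cc(OC)cc2O[C@@H]2[C@@]1(C)CC[C@@]21C(OS(=O)(=O)C(F)(F)F)=C(C(C)C)CC[C@H]1C | intermediate
16 | 6,8-bis[chloro(methoxy)methyl] derivative of 15 | CC(C)C[C@H]1c2c(OC)c(C(Cl)OC)c(OC)c(C(Cl)OC)c2O[C@@H]2[C@@]1(C)CC[C@@]21C(OS(=O)(=O)C(F)(F)F)=C(C(C)C)CC[C@H]1C | intermediate
17 | 6,8-diformyl enol triflate | CC(C)C[C@H]1c2c(OC)c(C=O)c(OC)c(C=O)c2O[C@@H]2[C@@]1(C)CC[C@@]21C(OS(=O)(=O)C(F)(F)F)=C(C(C)C)CC[C@H]1C | intermediate
18 | 5,7-di-O-methyl ether of the target | CC(C)C[C@H]1c2c(OC)c(C=O)c(OC)c(C=O)c2O[C@@H]2[C@@]1(C)CC[C@@]21C=C(C(C)C)CC[C@H]1C | intermediate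
19 | CNP0121396.1: 5,7-dihydroxy-4-isobutyl-3-methylchroman-6,8-dicarbaldehyde cis-fused at C2–C3 to a cyclopentane spiro-linked to 3-isopropyl-6-methylcyclohex-2-ene (2R,3S,4R; Cs R; C6' R) | CC(C)C[C@H]1c2c(O)c(C=O)c(O)c(C=O)c2O[C@@H]2[C@@]1(C)CC[C@@]21C=C(C(C)C)CC[C@H]1C | target

**Count and risks**

Total step count: 13. Longest linear sequence: 12 steps (steps 1–5 and 7–13); step 6 is the one-step menthone branch.

Steps most likely to fail:

1. Step 9. What may go wrong:
 - O-alkylation of the phenoxide set free by the retro-oxa-Michael cleavage, giving a seven-membered aryl ether.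
 - Slow C2 equilibration, which leaves the 2,3-trans epimer unreacted.
 - Eroded facial selectivity at Cs, if the O1/methyl interaction in the required transition state offsets the anti-methyl preference.

 Fallback, from 12 back to 14: the alkyl halide is replaced by an aldehyde so that every hetero-nucleophile addition becomes reversible. Bromide 12 is oxidized with Me3NO in DMSO (Kornblum-type oxidation) to the aldehyde F1. With catalytic t-BuOK in t-BuOH the same Cs enolate adds to the aldehyde in an intramolecular aldol reaction (5-exo-trig, anti to the C6' methyl) to give the spiro β-hydroxy ketone F2. Mesylation and DBU elimination away from the quaternary Cs give the cyclopentene ketone F3. Hydrogenation (H2, Pd/C) then gives 14.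

2. Step 7. What may go wrong: low reactivity of the neopentyl-type oxocarbenium ion towards the trisubstituted silyl enol ether, with protodesilylation of the nucleophile or loss of the silyl ether instead of C–C bond formation.

 Fallback, from 6 and 9 back to 11: 6 is reduced with i-Bu2AlH and lactol 7 is isolated. Heating 7 with menthone 9 and KOH in MeOH brings about a Claisen–Schmidt-type crossed aldol condensation of its non-enolizable hydroxy-aldehyde tautomer at the α-methylene of 9. This gives the aldol adduct F4 and, after loss of water, the enone F5, whose phenoxide closes the pyran ring by oxa-Michael addition to 11 (mixture of C2 epimers, as in the main route).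

3. Step 11. What may go wrong: incomplete second formylation, or Lewis-acid-induced demethylation or ether cleavage.

 Fallback, from 15 back to 18: the triflate is reduced first (Pd(OAc)2, PPh3, HCO2H, n-Bu3N) to the formyl-free alkene F6. Both free arene positions are brominated with N-bromosuccinimide (MeCN, 0 °C) to give the 6,8-dibromide F7. Double bromine–lithium exchange (t-BuLi, THF, −78 °C) and quenching with DMF then give 18.

**Further compounds**

F1 | step 9 | 2-[4-isobutyl-2-(3-isopropyl-6-methyl-2-oxocyclohexyl)-5,7-dimethoxy-3-methylchroman-3-yl]acetaldehyde | CC(C)C[C@H]1c2c(OC)cc(OC)cc2OC([C@@]1(C)CC=O)C1C(=O)[C@H](C(C)C)CC[C@H]1C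
F2 | step 9 | spiro β-hydroxy ketone (Cb–OH analogue of 14) | CC(C)C[C@H]1c2c(OC)cc(OC)cc2O[C@@H]2[C@@]1(C)CC(O)[C@@]21C(=O)C(C(C)C)CC[C@H]1C
F3 | step 9 | cyclopentene ketone (Ca=Cb analogue of 14) | CC(C)C[C@H]1c2c(OC)cc(OC)cc2O[C@@H]2[C@@]1(C)C=C[C@@]21C(=O)C(C(C)C)CC[C@H]1C
F4 | step 7 | aldol adduct of lactol 7 (open form) and menthone | CC(C)C[C@@H](c1c(O)cc(OC)cc1OC)[C@](C)(CCO[Si](C)(C)C(C)(C)C)C(O)C1C(=O)C(C(C)C)CC[C@H]1C
F5 | step 7 | enone from dehydration of F4 (silyl ether analogue of 13) | CC(C)C[C@@H](c1c(O)cc(OC)cc1OC)[C@](C)(CCO[Si](C)(C)C(C)(C)C)C=C1C(=O)C(C(C)C)CC[C@H]1C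
F6 | step 11 | formyl-free alkene (6,8-unsubstituted analogue of 18) | CC(C)C[C@H]1c2c(OC)cc(OC)cc2O[C@@H]2[C@@]1(C)CC[C@@]21C=C(C(C)C)CC[C@H]1C
F7 | step 11 | 6,8-dibromide of F6 | CC(C)C[C@H]1c2c(OC)c(Br)c(OC)c(Br)c2O[C@@H]2[C@@]1(C)CC[C@@]21C=C(C(C)C)CC[C@H]1C
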